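The route rests on cutting the C8–CH3 bond of the oxolane ring (O–C6–C7–C8–C9). C8, the methyl-bearing ring carbon between the C7 methylene and the enol-ether carbon C9, is the branch point of a 2-methyl-1-alkanol. In one operation, zirconium-catalysed asymmetric methylalumination and oxidation of the terminal C8=C9 alkene of homoallylic silyl ether 9 forms C8–CH3, sets C8 and delivers the C9 alcohol. Compound 9 spans C2–C9, with C6 fixed from (R)-epichlorohydrin, an (E)-trisubstituted C3=C4 alkene and a PMB ether at C2. C9 then becomes the alkyne that opens a glycidol-derived epoxide, a chromium allylation closes the 14-membered carbocycle at C1–C2, and a gold cyclisation forms the oxolane.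

Key step: step 7

Assumption: cembrane numbering is used (C1 carries the isopropylidene carbons C15–C17, C2 is the ketone, C3/C4 the epoxide, C6–O–C9 the oxolane bridge, C12 the acetoxy carbon), and the (+)-antipode of (NMI)2ZrCl2 is taken as the one that converts 1-alkenes into (S)-2-methyl-1-alkanols.

Step 1
Reactants: 1 (R)-epichlorohydrin
Product: 2 (R)-1-chloropent-4-en-2-ol
Conditions: vinylmagnesium bromide (1.3 equiv), CuI (10 mol %), THF, −40 to −20 °C
Reagents that add atoms: vinylmagnesium bromide, C=C[Mg]Br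
Why: Copper-catalysed Grignard opening of the terminal epoxide occurs by SN2 attack at the unsubstituted ring CH2 (future C7), so the carbinol centre (future C6) is not touched.

Step 2
Reactants: 2 (R)-1-chloropent-4-en-2-ol
Product: 3 (R)-2-allyloxirane
Conditions: powdered NaOH, Et2O, rt; distillation
Reagents that add atoms: none
Why: Intramolecular Williamson displacement of chloride by the alkoxide re-forms a terminal epoxide whose CH2 is now the future C5, without breaking a bond at the stereocentre.

Step 3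
Reactants: 3 (R)-2-allyloxirane
Product: 4 (R)-hept-1-en-6-yn-4-ol
Conditions: lithium acetylide–ethylenediamine complex (1.5 equiv), DMSO, 0 °C to rt
Reagents that add atoms: lithium acetylide (ethylenediamine complex), [Li]C#C
Why: SN2 alkynylation of the monosubstituted epoxide at its CH2 is a standard epoxide opening and keeps the C6 configuration (R).

Step 4
Reactants: 4 (R)-hept-1-en-6-yn-4-ol
Product: 5 (R)-tert-butyl(hept-1-en-6-yn-4-yloxy)dimethylsilane
Conditions: TBSCl, imidazole, DMF, rt
Reagents that add atoms: tert-butyldimethylsilyl chloride, CC(C)(C)[Si](C)(C)Cl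
Why: Standard silylation of a secondary alcohol, giving a bulky ether that shields the C6 oxygen in both carboalumination steps.

Step 5
Reactants: 5 (R)-tert-butyl(hept-1-en-6-yn-4-yloxy)dimethylsilane
Product: 8 (2E,5R)-5-[(tert-butyldimethylsilyl)oxy]-3-methylocta-2,7-dien-1-ol, via alkenyldimethylalane 6 (not isolated), via lithium alkenylalanate 7 (not isolated)
Conditions: AlMe3 (2.5 equiv), Cp2ZrCl2 (0.25 equiv), CH2Cl2, 0 °C to rt; volatiles removed; n-BuLi (1.0 equiv), THF, −78 °C; (CH2O)n, −78 °C to rt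
Reagents that add atoms: trimethylaluminium, C[Al](C)C; paraformaldehyde (as formaldehyde), C=O
Why: Negishi carboalumination adds methyl (to C4) and aluminium (to C3) syn across the terminal alkyne, the monosubstituted alkene being far less reactive with the achiral zirconocene, and the derived ate complex is hydroxymethylated with retention to give the (E)-trisubstituted allylic alcohol.

Step 6
Reactants: 8 (2E,5R)-5-[(tert-butyldimethylsilyl)oxy]-3-methylocta-2,7-dien-1-ol
Product: 9 tert-butyl{[(4R,6E)-8-[(4-methoxybenzyl)oxy]-6-methylocta-1,6-dien-4-yl]oxy}dimethylsilane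
Conditions: NaH, 4-methoxybenzyl chloride, Bu4NI (cat.), THF/DMF, 0 °C to rt
Reagents that add atoms: 4-methoxybenzyl chloride, COc1ccc(CCl)cc1
Why: Williamson etherification of the primary allylic alkoxide, to which the secondary silyl ether is stable.

Step 7
Reactants: 9 tert-butyl{[(4R,6E)-8-[(4-methoxybenzyl)oxy]-6-methylocta-1,6-dien-4-yl]oxy}dimethylsilane
Product: 11 (2S,4R,6E)-4-[(tert-butyldimethylsilyl)oxy]-8-[(4-methoxybenzyl)oxy]-2,6-dimethyloct-6-en-1-ol, via alkyldimethylalane 10 (not isolated)
Conditions: AlMe3 (3 equiv), (+)-bis(1-neomenthylindenyl)zirconium dichloride, (+)-(NMI)2ZrCl2 (5 mol %), CH2Cl2, 0 °C to rt; then O2, 0 °C; aq. NaOH work-up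
Reagents that add atoms: trimethylaluminium, C[Al](C)C; dioxygen, O=O
Why: The chiral methylzirconocene cation formed from (NMI)2ZrCl2 and AlMe3 binds the monosubstituted C8=C9 alkene and inserts it with methyl going to C8 and zirconium to C9, after which Zr-to-Al transmetalation gives alane 10 and O2 oxidises the primary C9–Al bond to the alcohol. The closest known reaction type is exactly this zirconium-catalysed asymmetric methylalumination–oxidation of 1-alkenes to 2-methyl-1-alkanols, including substrates that carry remote silyl ethers. No ring is closed. The new C8 centre (S) is set by the enantioface selection of the C2-symmetric bis(neomenthylindenyl) ligand set, while C6 (R) is already fixed, so a facial error should appear as a C8 epimer that can be separated. The step needs chemoselectivity for the terminal alkene (the trisubstituted C3=C4 alkene is too hindered to insert), regioselectivity for methyl at the internal carbon (secured by the preference for a primary alkylzirconium) and facial selectivity; the bulky TBS group at C6 and the remote, weakly basic PMB ether should keep both oxygens off the cationic zirconium.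

Step 8
Reactants: 11 (2S,4R,6E)-4-[(tert-butyldimethylsilyl)oxy]-8-[(4-methoxybenzyl)oxy]-2,6-dimethyloct-6-en-1-ol
Product: 12 (2S,4R,6E)-4-[(tert-butyldimethylsilyl)oxy]-8-[(4-methoxybenzyl)oxy]-2,6-dimethyloct-6-enal
Conditions: Dess–Martin periodinane, NaHCO3, CH2Cl2, 0 °C to rt
Reagents that add atoms: none
Why: Buffered Dess–Martin oxidation of the primary alcohol is mild enough to give the α-methyl aldehyde without epimerising C8, and the crude aldehyde is used directly.

Step 9
Reactants: 12 (2S,4R,6E)-4-[(tert-butyldimethylsilyl)oxy]-8-[(4-methoxybenzyl)oxy]-2,6-dimethyloct-6-enal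
Product: 13 tert-butyl{[(3S,5R,7E)-9-[(4-methoxybenzyl)oxy]-3,7-dimethylnon-7-en-1-yn-5-yl]oxy}dimethylsilane
Conditions: dimethyl (1-diazo-2-oxopropyl)phosphonate, K2CO3, MeOH, 0 °C to rt
Reagents that add atoms: dimethyl (1-diazo-2-oxopropyl)phosphonate, COP(=O)(OC)C(=[N+]=[N-])C(C)=O
Why: Ohira–Bestmann homologation (Seyferth–Gilbert type) turns the aldehyde into the terminal alkyne, adding C10, under carbonate conditions that normally preserve an α-stereocentre.

Step 10
Reactants: 14 (S)-2-methylglycidol
Product: 15 (R)-2-methylhex-5-ene-1,2-diol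
Conditions: allylmagnesium chloride (2.5 equiv), CuI (10 mol %), THF, −40 to 0 °C
Reagents that add atoms: allylmagnesium chloride, C=CC[Mg]Cl
Why: After deprotonation of the hydroxyl, copper-catalysed SN2 opening by the allyl Grignard reagent occurs at the unsubstituted epoxide carbon (future C13) and leaves the quaternary carbinol centre (future C12) intact.

Step 11
Reactants: 15 (R)-2-methylhex-5-ene-1,2-diol
Product: 17 (R)-2-(but-3-en-1-yl)-2-methyloxirane, via primary tosylate 16 (not isolated)
Conditions: NaH (2.2 equiv), 1-(p-tolylsulfonyl)imidazole (1.05 equiv), THF, 0 °C to rt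
Reagents that add atoms: none
Why: Selective sulfonylation of the primary alkoxide followed by 3-exo-tet closure by the tertiary alkoxide moves the epoxide to the other arm, so C12 becomes (R) with its ring CH2 as the future C11 and no bond to the stereocentre is broken.

Step 12
Reactants: 17 (R)-2-(but-3-en-1-yl)-2-methyloxirane
Product: 18 (2E)-2-methyl-5-[(2R)-2-methyloxiran-2-yl]pent-2-enal
Conditions: methacrolein (10 equiv), second-generation Grubbs catalyst RuCl2(=CHPh)(PCy3)(H2IMes) (5 mol %), CH2Cl2, 40 °C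
Reagents that add atoms: methacrolein, CC(=C)C=O
Why: Olefin cross-metathesis of a terminal alkene with excess methacrolein should give the (E)-2-methyl enal, and the 2,2-disubstituted epoxide is inert to the ruthenium carbene.

Step 13
Reactants: 18 (2E)-2-methyl-5-[(2R)-2-methyloxiran-2-yl]pent-2-enal
Product: 19 (2E)-2-methyl-5-[(2R)-2-methyloxiran-2-yl]pent-2-en-1-ol
Conditions: DIBAL-H (1.1 equiv), CH2Cl2, −78 °C; Rochelle salt work-up
Reagents that add atoms: none
Why: 1,2-Reduction of the enal by DIBAL-H at low temperature leaves the epoxide and the alkene untouched.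

Step 14
Reactants: 19 (2E)-2-methyl-5-[(2R)-2-methyloxiran-2-yl]pent-2-en-1-ol
Product: 20 triethyl{[(2E)-2-methyl-5-[(2R)-2-methyloxiran-2-yl]pent-2-en-1-yl]oxy}silane
Conditions: Et3SiCl, imidazole, CH2Cl2, 0 °C
Reagents that add atoms: chlorotriethylsilane, CC[Si](CC)(CC)Cl
Why: Standard silylation gives a primary triethylsilyl ether that can later be removed in the presence of the secondary TBS ether.

Step 15
Reactants: 13 tert-butyl{[(3S,5R,7E)-9-[(4-methoxybenzyl)oxy]-3,7-dimethylnon-7-en-1-yn-5-yl]oxy}dimethylsilane; 20 triethyl{[(2E)-2-methyl-5-[(2R)-2-methyloxiran-2-yl]pent-2-en-1-yl]oxy}silane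
Product: 22 open-chain tertiary alcohol (6R,8S,12R), C2 OPMB, (E)-C3=C4, C6 OTBS, C8 methyl, C9≡C10, C12 OH and methyl, (E)-C1=C15, C16 OTES, via lithium acetylide 21 (not isolated)
Conditions: 13 (1.3 equiv), n-BuLi, THF, −78 °C; BF3·OEt2, then 20, −78 °C
Reagents that add atoms: none
Why: BF3-assisted opening of the 2,2-disubstituted epoxide by the lithium acetylide at its CH2 forms the C10–C11 bond and releases the tertiary C12 alcohol with its configuration (R) unchanged.

Step 16
Reactants: 22 open-chain tertiary alcohol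
Product: 23 open-chain tertiary acetate (C12 OAc, otherwise as 22)
Conditions: Ac2O, DMAP, Et3N, CH2Cl2, rt
Reagents that add atoms: acetic anhydride, CC(=O)OC(C)=O
Why: DMAP-catalysed acylation acetylates the only free hydroxyl, the tertiary homopropargylic alcohol.

Step 17
Reactants: 23 open-chain tertiary acetate
Product: 24 C16 allylic alcohol (C16 OH, otherwise as 23)
Conditions: PPTS (cat.), MeOH/CH2Cl2, 0 °C
Reagents that add atoms: none
Why: Mild acid methanolysis cleaves the primary triethylsilyl ether much faster than the secondary TBS ether and leaves the tertiary acetate and PMB ether intact.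

Step 18
Reactants: 24 C16 allylic alcohol
Product: 26 C16 allylic chloride (C16 Cl, otherwise as 24), via allylic mesylate 25 (not isolated)
Conditions: MsCl, LiCl, 2,4,6-collidine, DMF, 0 °C
Reagents that add atoms: lithium chloride, [Li+].[Cl-]
Why: Mesylation and in situ SN2 displacement by chloride convert the primary allylic alcohol into the chloride without allylic transposition, and acetate, PMB and TBS groups are inert.

Step 19
Reactants: 26 C16 allylic chloride
Product: 27 C2 allylic alcohol (C2 OH, C16 Cl, C6 OTBS, C12 OAc)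
Conditions: DDQ, CH2Cl2/pH 7 buffer, 0 °C
Reagents that add atoms: none
Why: Oxidative cleavage of the PMB ether by DDQ in buffered wet CH2Cl2 leaves the silyl ether, acetate, alkyne and allylic chloride untouched.

Step 20
Reactants: 27 C2 allylic alcohol
Product: 28 (3S,4S)-epoxy alcohol (C3–C4 epoxide, C2 OH, otherwise as 27)
Conditions: Ti(OiPr)4 (20 mol %), L-(+)-diethyl tartrate (25 mol %), t-BuOOH, 4 Å MS, CH2Cl2, −20 °C
Reagents that add atoms: tert-butyl hydroperoxide, CC(C)(C)OO
Why: Sharpless asymmetric epoxidation of the (E)-3,3-disubstituted allylic alcohol with L-(+)-diethyl tartrate delivers oxygen to the face that gives the (2S,3S)-epoxy alcohol, which is the C3/C4 configuration of the target, and only the allylic-alcohol alkene reacts.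

Step 21
Reactants: 28 (3S,4S)-epoxy alcohol
Product: 29 epoxy aldehyde (C2 CHO, C16 Cl)
Conditions: Dess–Martin periodinane, NaHCO3, CH2Cl2, 0 °C
Reagents that add atoms: none
Why: Buffered Dess–Martin oxidation gives the α,β-epoxy aldehyde without opening the epoxide, and it is used at once.

Step 22
Reactants: 29 epoxy aldehyde
Product: 31 macrocyclic homoallylic alcohol (14-membered ring, C2 OH, C1 isopropenyl, mixture at C1 and C2), via allylchromium dichloride 30 (not isolated)
Conditions: CrCl2 (10 equiv), LiI (cat.), 4 Å MS, THF, rt, slow addition of 29 (final 2 mM)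
Reagents that add atoms: none
Why: In this Nozaki–Hiyama allylation CrCl2 reduces the allylic chloride to an allylchromium species that adds through its γ-carbon C1 to the C2 aldehyde under high dilution and closes the 14-membered carbocycle, the C1 and C2 configurations being irrelevant because both centres are planarised in step 23.

Step 23
Reactants: 31 macrocyclic homoallylic alcohol
Product: 33 macrocyclic epoxy enone (C2 ketone, C1 isopropylidene, C6 OTBS), via isopropenyl ketone 32 (not isolated)
Conditions: Dess–Martin periodinane, NaHCO3, CH2Cl2, rt; then DBU, CH2Cl2, rt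
Reagents that add atoms: none
Why: Dess–Martin oxidation gives the β,γ-unsaturated ketone, and DBU-mediated dienolate formation with γ-protonation should move the double bond into conjugation as the isopropylidene ketone, merging all C1/C2 isomers while the non-enolisable epoxide carbon C3 is unaffected.

Step 24
Reactants: 33 macrocyclic epoxy enone
Product: 34 C6 alcohol (C6 OH, C9≡C10 alkyne)
Conditions: HF·pyridine, pyridine, THF, 0 °C to rt
Reagents that add atoms: none
Why: Buffered fluoride desilylation removes the secondary TBS ether without affecting the tertiary acetate, epoxy ketone or alkyne.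

Step 25
Reactants: 34 C6 alcohol
Product: 35 CNP0162736.1
Conditions: AuCl (5 mol %), K2CO3 (10 mol %), MeCN, rt
Reagents that add atoms: none
Why: Gold-catalysed 5-exo-dig hydroalkoxylation adds the C6 hydroxyl and gold anti across the activated C9≡C10 alkyne, and protodeauration with retention then gives the (Z)-exocyclic enol ether and closes the oxolane ring, with carbonate buffering against migration of the double bond into the ring.

Compound list
1 | (R)-epichlorohydrin | ClC[C@H]1CO1 | starting material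
2 | (R)-1-chloropent-4-en-2-ol | ClC[C@H](O)CC=C | intermediate
3 | (R)-2-allyloxirane | C=CC[C@@H]1CO1 | intermediate
4 | (R)-hept-1-en-6-yn-4-ol | C=CC[C@@H](O)CC#C | intermediate
5 | (R)-tert-butyl(hept-1-en-6-yn-4-yloxy)dimethylsilane | C=CC[C@@H](O[Si](C)(C)C(C)(C)C)CC#C | intermediate
6 | (E)-alkenyldimethylalane from 5 (Al on C3, methyl on C4) | C=CC[C@@H](O[Si](C)(C)C(C)(C)C)C/C(C)=C/[Al](C)C | intermediate
7 | lithium butyl(alkenyl)dimethylaluminate from 6 | C=CC[C@@H](O[Si](C)(C)C(C)(C)C)C/C(C)=C/[Al-](C)(C)CCCC.[Li+] | intermediate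
8 | (2E,5R)-5-[(tert-butyldimethylsilyl)oxy]-3-methylocta-2,7-dien-1-ol | C=CC[C@@H](O[Si](C)(C)C(C)(C)C)C/C(C)=C/CO | intermediate
9 | tert-butyl{[(4R,6E)-8-[(4-methoxybenzyl)oxy]-6-methylocta-1,6-dien-4-yl]oxy}dimethylsilane (precursor of the key step) | C=CC[C@@H](O[Si](C)(C)C(C)(C)C)C/C(C)=C/COCc1ccc(OC)cc1 | intermediate
10 | (2S,4R)-2-methylalkyl dimethylalane from 9 (Al on C9) | C[Al](C)C[C@@H](C)C[C@@H](O[Si](C)(C)C(C)(C)C)C/C(C)=C/COCc1ccc(OC)cc1 | intermediate
11 | (2S,4R,6E)-4-[(tert-butyldimethylsilyl)oxy]-8-[(4-methoxybenzyl)oxy]-2,6-dimethyloct-6-en-1-ol (product of the key step) | OC[C@@H](C)C[C@@H](O[Si](C)(C)C(C)(C)C)C/C(C)=C/COCc1ccc(OC)cc1 | intermediate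
12 | (2S,4R,6E)-4-[(tert-butyldimethylsilyl)oxy]-8-[(4-methoxybenzyl)oxy]-2,6-dimethyloct-6-enal | O=C[C@@H](C)C[C@@H](O[Si](C)(C)C(C)(C)C)C/C(C)=C/COCc1ccc(OC)cc1 | intermediate
13 | tert-butyl{[(3S,5R,7E)-9-[(4-methoxybenzyl)oxy]-3,7-dimethylnon-7-en-1-yn-5-yl]oxy}dimethylsilane | C#C[C@@H](C)C[C@@H](O[Si](C)(C)C(C)(C)C)C/C(C)=C/COCc1ccc(OC)cc1 | intermediate
14 | (S)-2-methylglycidol | C[C@]1(CO)CO1 | starting material
15 | (R)-2-methylhex-5-ene-1,2-diol | C[C@](O)(CO)CCC=C | intermediate
16 | (R)-2-hydroxy-2-methylhex-5-en-1-yl 4-methylbenzenesulfonate | C[C@](O)(COS(=O)(=O)c1ccc(C)cc1)CCC=C | intermediate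
17 | (R)-2-(but-3-en-1-yl)-2-methyloxirane | C[C@@]1(CCC=C)CO1 | intermediate
18 | (2E)-2-methyl-5-[(2R)-2-methyloxiran-2-yl]pent-2-enal | C[C@@]1(CC/C=C(\C)C=O)CO1 | intermediate
19 | (2E)-2-methyl-5-[(2R)-2-methyloxiran-2-yl]pent-2-en-1-ol | C[C@@]1(CC/C=C(\C)CO)CO1 | intermediate
20 | triethyl{[(2E)-2-methyl-5-[(2R)-2-methyloxiran-2-yl]pent-2-en-1-yl]oxy}silane | C[C@@]1(CC/C=C(\C)CO[Si](CC)(CC)CC)CO1 | intermediate
21 | lithium acetylide of 13 | [Li]C#C[C@@H](C)C[C@@H](O[Si](C)(C)C(C)(C)C)C/C(C)=C/COCc1ccc(OC)cc1 | intermediate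
22 | open-chain tertiary alcohol (6R,8S,12R): C2 OPMB, (E)-C3=C4, C6 OTBS, C8 methyl, C9≡C10, C12 OH and methyl, (E)-C1=C15, C16 OTES | C[C@@](O)(CC/C=C(\C)CO[Si](CC)(CC)CC)CC#C[C@@H](C)C[C@@H](O[Si](C)(C)C(C)(C)C)C/C(C)=C/COCc1ccc(OC)cc1 | intermediate
23 | open-chain tertiary acetate (22 with C12 OAc) | CC(=O)O[C@](C)(CC/C=C(\C)CO[Si](CC)(CC)CC)CC#C[C@@H](C)C[C@@H](O[Si](C)(C)C(C)(C)C)C/C(C)=C/COCc1ccc(OC)cc1 | intermediate
24 | C16 allylic alcohol (23 with C16 OH) | CC(=O)O[C@](C)(CC/C=C(\C)CO)CC#C[C@@H](C)C[C@@H](O[Si](C)(C)C(C)(C)C)C/C(C)=C/COCc1ccc(OC)cc1 | intermediate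
25 | C16 allylic mesylate | CC(=O)O[C@](C)(CC/C=C(\C)COS(C)(=O)=O)CC#C[C@@H](C)C[C@@H](O[Si](C)(C)C(C)(C)C)C/C(C)=C/COCc1ccc(OC)cc1 | intermediate
26 | C16 allylic chloride (C2 OPMB) | CC(=O)O[C@](C)(CC/C=C(\C)CCl)CC#C[C@@H](C)C[C@@H](O[Si](C)(C)C(C)(C)C)C/C(C)=C/COCc1ccc(OC)cc1 | intermediate
27 | C2 allylic alcohol with C16 chloride | CC(=O)O[C@](C)(CC/C=C(\C)CCl)CC#C[C@@H](C)C[C@@H](O[Si](C)(C)C(C)(C)C)C/C(C)=C/CO | intermediate
28 | (3S,4S)-epoxy alcohol with C16 chloride | CC(=O)O[C@](C)(CC/C=C(\C)CCl)CC#C[C@@H](C)C[C@@H](O[Si](C)(C)C(C)(C)C)C[C@]1(C)O[C@H]1CO | intermediate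
29 | epoxy aldehyde with C16 chloride | CC(=O)O[C@](C)(CC/C=C(\C)CCl)CC#C[C@@H](C)C[C@@H](O[Si](C)(C)C(C)(C)C)C[C@]1(C)O[C@H]1C=O | intermediate
30 | allylchromium dichloride from 29 (Cr on C16) | CC(=O)O[C@](C)(CC/C=C(\C)C[Cr](Cl)Cl)CC#C[C@@H](C)C[C@@H](O[Si](C)(C)C(C)(C)C)C[C@]1(C)O[C@H]1C=O | intermediate
31 | 14-membered homoallylic alcohol: C2 OH, C1 isopropenyl (mixture at C1, C2), C3–C4 epoxide, C6 OTBS, C9≡C10, C12 OAc | CC(=O)O[C@@]1(C)CC#C[C@@H](C)C[C@@H](O[Si](C)(C)C(C)(C)C)C[C@]2(C)O[C@H]2C(O)C(C(C)=C)CC1 | intermediate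
32 | 14-membered β,γ-unsaturated ketone: C2 ketone, C1 isopropenyl | CC(=O)O[C@@]1(C)CC#C[C@@H](C)C[C@@H](O[Si](C)(C)C(C)(C)C)C[C@]2(C)O[C@H]2C(=O)C(C(C)=C)CC1 | intermediate
33 | 14-membered epoxy enone: C2 ketone, C1 isopropylidene, C6 OTBS | CC(=O)O[C@@]1(C)CC#C[C@@H](C)C[C@@H](O[Si](C)(C)C(C)(C)C)C[C@]2(C)O[C@H]2C(=O)C(=C(C)C)CC1 | intermediate
34 | 14-membered hydroxy alkyne: 33 with C6 OH | CC(=O)O[C@@]1(C)CC#C[C@@H](C)C[C@@H](O)C[C@]2(C)O[C@H]2C(=O)C(=C(C)C)CC1 | intermediate
35 | CNP0162736.1 | CC(=O)O[C@@]1(C)C/C=C2\O[C@H](C[C@@H]2C)C[C@]2(C)O[C@H]2C(=O)C(=C(C)C)CC1 | target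

Total step count: 25. Longest linear sequence: 20 steps (steps 1–9 and 15–25, from (R)-epichlorohydrin); the epoxide branch (steps 10–14) is 5 steps.

Steps most likely to fail

Step 22. The ring closure may lose out to intermolecular coupling, the allylic chloride may be reduced too slowly, or the epoxy aldehyde may be degraded by the chromium salts. The fallback joins the halves first and closes the ring at C9≡C10 by alkyne metathesis; it sets out from 13 and 20 and returns at 33. Alkyne 13 would be deprotonated (via 21) and methylated with MeI to the methyl-capped alkyne F1, then taken through DDQ cleavage to the allylic alcohol F2, Sharpless epoxidation with L-(+)-diethyl tartrate to the epoxy alcohol F3 and Dess–Martin oxidation to the epoxy aldehyde F4. Epoxide 20 would be opened with 1-propynyllithium and BF3·OEt2 to the tertiary alcohol F5, acetylated to the acetate F6, desilylated to the allylic alcohol F7 and converted through the mesylate F8 into the allylic chloride F9. Intermolecular Nozaki–Hiyama allylation of F4 with F9 (CrCl2, through the allylchromium species F10) should give the open-chain diyne alcohol F11. Dess–Martin oxidation to the isopropenyl ketone F12 and DBU isomerisation would give the diyne enone F13. Ring-closing alkyne metathesis with Mo(≡CC6H4-4-OMe)(OSiPh3)3 in toluene over 5 Å MS, which takes up the 2-butyne, should then form 33.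

Step 25. The hydroxyl may add in the 6-endo sense, the acetate carbonyl may compete for the activated alkyne, or the exocyclic enol ether may hydrate or slip into the ring with loss of the C8 centre. The fallback replaces the catalytic hydroalkoxylation by halocyclisation and reduction; it sets out from 34 and returns at 35. Iodoetherification with I2 and NaHCO3 in MeCN at 0 °C (anti 5-exo-dig addition) should give the (E)-iodo enol ether F14. Hydrodeiodination with Pd(PPh3)4, HCO2H and Et3N proceeds with retention of alkene geometry and would deliver 35 under non-acidic conditions.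

Step 7. Facial selectivity may be insufficient, giving a C8 epimer mixture, or the carbometalation may stall through oxygen coordination to the catalyst. The fallback installs the methyl by auxiliary-controlled enolate alkylation; it sets out from 9 and returns at 11. Chemoselective hydroboration of the terminal alkene with 9-BBN and oxidative work-up would give the primary alcohol F15, and TEMPO/PhI(OAc)2 in aqueous MeCN the acid F16. Activation with pivaloyl chloride as the mixed anhydride F17 and acylation of lithiated (S)-4-benzyl-oxazolidin-2-one would give the imide F18. Enolisation with NaHMDS to the (Z)-sodium enolate F19 and methylation with MeI on the face opposite the benzyl group should give the (S)-α-methyl imide F20. LiBH4 reduction then releases the auxiliary and returns alcohol 11.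

Further compounds
F1 | step 22 | methyl-capped alkyne from 13 | CC#C[C@@H](C)C[C@@H](O[Si](C)(C)C(C)(C)C)C/C(C)=C/COCc1ccc(OC)cc1
F2 | step 22 | allylic alcohol (F1 without PMB) | CC#C[C@@H](C)C[C@@H](O[Si](C)(C)C(C)(C)C)C/C(C)=C/CO
F3 | step 22 | (3S,4S)-epoxy alcohol of F2 | CC#C[C@@H](C)C[C@@H](O[Si](C)(C)C(C)(C)C)C[C@]1(C)O[C@H]1CO
F4 | step 22 | epoxy aldehyde of F3 | CC#C[C@@H](C)C[C@@H](O[Si](C)(C)C(C)(C)C)C[C@]1(C)O[C@H]1C=O
F5 | step 22 | (R)-tertiary alcohol from 20 and propynyllithium | C[C@@](O)(CC/C=C(\C)CO[Si](CC)(CC)CC)CC#CC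
F6 | step 22 | acetate of F5 | CC(=O)O[C@](C)(CC/C=C(\C)CO[Si](CC)(CC)CC)CC#CC
F7 | step 22 | allylic alcohol (F6 without TES) | CC(=O)O[C@](C)(CC/C=C(\C)CO)CC#CC
F8 | step 22 | allylic mesylate of F7 | CC(=O)O[C@](C)(CC/C=C(\C)COS(C)(=O)=O)CC#CC
F9 | step 22 | allylic chloride from F8 | CC(=O)O[C@](C)(CC/C=C(\C)CCl)CC#CC
F10 | step 22 | allylchromium dichloride from F9 | CC(=O)O[C@](C)(CC/C=C(\C)C[Cr](Cl)Cl)CC#CC
F11 | step 22 | open-chain diyne homoallylic alcohol (C1–C2 bond formed, mixture at C1 and C2) | CC#C[C@@H](C)C[C@@H](O[Si](C)(C)C(C)(C)C)C[C@]1(C)O[C@H]1C(O)C(C(C)=C)CC[C@](C)(CC#CC)OC(C)=O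
F12 | step 22 | open-chain diyne isopropenyl ketone | CC#C[C@@H](C)C[C@@H](O[Si](C)(C)C(C)(C)C)C[C@]1(C)O[C@H]1C(=O)C(C(C)=C)CC[C@](C)(CC#CC)OC(C)=O
F13 | step 22 | open-chain diyne isopropylidene ketone | CC#C[C@@H](C)C[C@@H](O[Si](C)(C)C(C)(C)C)C[C@]1(C)O[C@H]1C(=O)C(=C(C)C)CC[C@](C)(CC#CC)OC(C)=O
F14 | step 25 | (E)-10-iodo enol ether of the target skeleton | CC(=O)O[C@@]1(C)C/C(I)=C2\O[C@H](C[C@@H]2C)C[C@]2(C)O[C@H]2C(=O)C(=C(C)C)CC1
F15 | step 7 | primary alcohol from hydroboration of 9 | OCCC[C@@H](O[Si](C)(C)C(C)(C)C)C/C(C)=C/COCc1ccc(OC)cc1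
F16 | step 7 | carboxylic acid from F15 | OC(=O)CC[C@@H](O[Si](C)(C)C(C)(C)C)C/C(C)=C/COCc1ccc(OC)cc1
F17 | step 7 | mixed pivalic anhydride of F16 | CC(C)(C)C(=O)OC(=O)CC[C@@H](O[Si](C)(C)C(C)(C)C)C/C(C)=C/COCc1ccc(OC)cc1
F18 | step 7 | N-acyl (S)-4-benzyl-oxazolidin-2-one | O=C(CC[C@@H](O[Si](C)(C)C(C)(C)C)C/C(C)=C/COCc1ccc(OC)cc1)N1[C@@H](Cc2ccccc2)COC1=O
F19 | step 7 | (Z)-sodium enolate of F18 | [Na+].[O-]/C(=C\C[C@@H](O[Si](C)(C)C(C)(C)C)C/C(C)=C/COCc1ccc(OC)cc1)N1[C@@H](Cc2ccccc2)COC1=O
F20 | step 7 | (S)-α-methyl imide | O=C([C@@H](C)C[C@@H](O[Si](C)(C)C(C)(C)C)C/C(C)=C/COCc1ccc(OC)cc1)N1[C@@H](Cc2ccccc2)COC1=O
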